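**Assumption:** the target is taken exactly as drawn. For names the macrocycle is numbered C1 (ester carbinol), C2=C3, C4 (quaternary), C5, C6=C7 (C7 bears CHO), C8, C9, C10–C11 (epoxide, C11 bears CH3), which gives (1S,4R,10R,11S), 2E, 6E and an E side-chain alkene.

## Retrosynthetic overview

1. The ester comes last, by Mitsunobu inversion of the (1R) epoxy alcohol with 3-methylbut-2-enoic acid. The oxirane comes from Sharpless epoxidation of the C10=C11 alkene of a macrocyclic bis-allylic alcohol.
2. The eleven-membered carbocycle is closed at C1–C11 by a Ni/Cr alkenyl iodide–aldehyde coupling. The C6=C7 enal comes from a Wittig reaction with a formyl-stabilised ylide.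
3. C1–C6, the C4 methyl and the C1 oxygen are the six ring carbons, the methyl and the oxygen of p-cresol. The cresol-derived ring is opened between C1 and C6 by glycol cleavage.
4. The quaternary C4 comes from oxidative dearomatisation (para-allylation) of p-cresol to a prochiral dienone. A desymmetrising Rh–H conjugate hydrosilylation with in-flask Rubottom oxidation sets C4.
5. Ring order: arene → cyclohexadienone → ring opened → eleven-membered carbocycle (step 11) → oxirane (step 12).

## Route

Step 1
Reactants: 1 4-methylphenol (p-cresol); 2 allyltrimethylsilane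
Product: 3 4-allyl-4-methylcyclohexa-2,5-dien-1-one
Conditions: PhI(OAc)2 (1.1 equiv), 2 (4 equiv), (CF3)2CHOH, 0 °C, 10 min
Reagents that add atoms: none
Why: Oxidative dearomatisation (phenol umpolung, oxidative Hosomi–Sakurai allylation): the phenoxenium-type intermediate is attacked by the allylsilane at the methyl-bearing para carbon, which creates the prochiral quaternary carbon without a stereocentre yet.

Step 2
Reactants: 3 4-allyl-4-methylcyclohexa-2,5-dien-1-one; 4 2-methylbut-3-en-2-ol
Product: 5 4-[(2E)-4-hydroxy-4-methylpent-2-en-1-yl]-4-methylcyclohexa-2,5-dien-1-one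
Conditions: second-generation Hoveyda–Grubbs catalyst RuCl2(=CH-C6H4-2-OiPr)(H2IMes) (3 mol%), 4 (5 equiv), CH2Cl2, 40 °C
Reagents that add atoms: none
Why: Olefin cross-metathesis of the terminal allyl group with an excess of the hindered tertiary allylic alcohol gives the E alkene under thermodynamic control, while the electron-poor ring enone C=C bonds do not take part.

Step 3
Reactants: 5 4-[(2E)-4-hydroxy-4-methylpent-2-en-1-yl]-4-methylcyclohexa-2,5-dien-1-one
Product: 7 (4R)-6-hydroxy-4-[(2E)-4-hydroxy-4-methylpent-2-en-1-yl]-4-methylcyclohex-2-en-1-one (both C6 epimers), via silyl dienol ether 6 (not isolated)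
Conditions: Rh(OAc)2(H2O)(iPr-Phebox) (2 mol%, ligand antipode that reduces the arm shown), (EtO)2MeSiH (1.5 equiv), toluene, 50 °C; then mCPBA (1.05 equiv), NaHCO3, CH2Cl2, −20 °C; then citric acid, MeOH
Reagents that add atoms: 3-chloroperbenzoic acid, OOC(=O)c1cccc(Cl)c1; diethoxy(methyl)silane, CCO[SiH](C)OCC (silicon stays only in 6)
Why: Proposed new method: the Rh–H adds 1,4 to only one of the two enantiotopic enone arms because the chiral Phebox pocket has to seat CH3 and the long CH2 chain differently, which sets C4; over-reduction cannot occur since the product is a silyl dienol ether, and mCPBA then epoxidises only this electron-rich C=C (Rubottom) to give the α′-hydroxy enone; the closest known reaction types are Rh(Phebox)-catalysed desymmetrising conjugate hydrosilylation of 4,4-disubstituted cyclohexa-2,5-dienones and Rubottom oxidation of 2-silyloxy-1,3-dienes.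

Step 4
Reactants: 7 (4R)-6-hydroxy-4-[(2E)-4-hydroxy-4-methylpent-2-en-1-yl]-4-methylcyclohex-2-en-1-one
Product: 8 (5R)-5-[(2E)-4-hydroxy-4-methylpent-2-en-1-yl]-5-methylcyclohex-3-ene-1,2-diol (diol diastereomers)
Conditions: NaBH4, CeCl3·7H2O, MeOH, −78 → 0 °C
Reagents that add atoms: none
Why: Luche reduction delivers hydride 1,2 to the enone carbonyl to give the vicinal diol, and both carbinol centres are destroyed in the next step so their configuration does not matter.

Step 5
Reactants: 8 (5R)-5-[(2E)-4-hydroxy-4-methylpent-2-en-1-yl]-5-methylcyclohex-3-ene-1,2-diol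
Product: 10 (2E,4R)-4-[(2E)-4-hydroxy-4-methylpent-2-en-1-yl]-4-methylhex-2-enedial, via (2Z)-dialdehyde 9 (not isolated)
Conditions: NaIO4, THF/pH 7 buffer, 0 °C; extract; then I2 (2 mol%), CH2Cl2, visible light, rt; Na2S2O3 wash
Reagents that add atoms: none
Why: Malaprade glycol cleavage opens the ring between the former C1 and C6 of the cresol ring to give both aldehydes, and iodine-atom-catalysed isomerisation turns the strained cis enal (CHO cis to the quaternary carbon) into the E enal without touching C4.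

Step 6
Reactants: 11 hex-4-yn-1-ol
Product: 13 (4E)-5-iodohex-4-en-1-ol, via alkenylzirconocene chloride 12 (not isolated)
Conditions: Cp2Zr(H)Cl (2.3 equiv), THF, 40 °C; then I2, 0 °C
Reagents that add atoms: iodine, [I][I]
Why: Schwartz hydrozirconation adds Zr–H syn, zirconium settles on the methyl-bearing alkyne carbon after equilibration with excess reagent, and iododezirconation with retention gives the E 2-iodoalkene.

Step 7
Reactants: 13 (4E)-5-iodohex-4-en-1-ol
Product: 14 (2E)-2,6-diiodohex-2-ene
Conditions: I2, PPh3, imidazole, CH2Cl2, 0 °C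
Reagents that add atoms: iodine, [I][I]
Why: Appel-type iodination proceeds by SN2 at the activated primary carbinol, and the alkenyl iodide is inert.

Step 8
Reactants: 14 (2E)-2,6-diiodohex-2-ene
Product: 15 [(4E)-5-iodohex-4-en-1-yl]triphenylphosphonium iodide
Conditions: PPh3, MeCN, 80 °C
Reagents that add atoms: triphenylphosphine, c1ccc(cc1)P(c1ccccc1)c1ccccc1
Why: SN2 quaternisation takes place only at the primary alkyl iodide because the sp2 C–I bond does not react with phosphines under these conditions.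

Step 9
Reactants: 15 [(4E)-5-iodohex-4-en-1-yl]triphenylphosphonium iodide; 16 ethyl formate
Product: 18 (5E)-6-iodo-2-(triphenyl-λ5-phosphanylidene)hept-5-enal, via phosphonium ylide 17 (not isolated)
Conditions: NaN(SiMe3)2 (2.1 equiv), THF, −78 °C; then 16, −78 → 0 °C
Reagents that add atoms: none
Why: C-formylation of a non-stabilised ylide: acyl transfer from the formate gives an α-formyl phosphonium ion that the second equivalent of base deprotonates to the formyl-stabilised ylide.

Step 10
Reactants: 10 (2E,4R)-4-[(2E)-4-hydroxy-4-methylpent-2-en-1-yl]-4-methylhex-2-enedial; 18 (5E)-6-iodo-2-(triphenyl-λ5-phosphanylidene)hept-5-enal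
Product: 19 (2E,4R,6E)-4-[(2E)-4-hydroxy-4-methylpent-2-en-1-yl]-7-[(3E)-4-iodopent-3-en-1-yl]-4-methylocta-2,6-dienedial
Conditions: 18 (1.0 equiv), toluene, 90 °C
Reagents that add atoms: none
Why: Wittig olefination with a formyl-stabilised ylide is faster at the saturated aldehyde than at the conjugated one and gives the E 2-alkyl enal (CHO trans to the new β-substituent), which is the C6=C7 geometry of the target.

Step 11
Reactants: 19 (2E,4R,6E)-4-[(2E)-4-hydroxy-4-methylpent-2-en-1-yl]-7-[(3E)-4-iodopent-3-en-1-yl]-4-methylocta-2,6-dienedial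
Product: 20 (1R,2E,4R,6E,10E)-1-hydroxy-4-[(2E)-4-hydroxy-4-methylpent-2-en-1-yl]-4,11-dimethylcycloundeca-2,6,10-triene-7-carbaldehyde
Conditions: CrCl2 (6 equiv), NiCl2 (5 mol%), chiral 2-(4-isopropyl-4,5-dihydrooxazol-2-yl)aryl methanesulfonamide ligand (antipode giving the 1R carbinol), Et3N, THF, rt, slow addition to 2 mM
Reagents that add atoms: none
Why: Nozaki–Hiyama–Kishi macrocyclisation: the alkenylchromium can reach only the C1 enal (addition to the C7 formyl group would need a trans-cyclohexene), the alkene geometry is retained, and the chiral sulfonamide on chromium selects the aldehyde face to set C1 as R.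

Step 12
Reactants: 20 (1R,2E,4R,6E,10E)-1-hydroxy-4-[(2E)-4-hydroxy-4-methylpent-2-en-1-yl]-4,11-dimethylcycloundeca-2,6,10-triene-7-carbaldehyde
Product: 21 (1R,2E,4R,6E,10R,11R)-10,11-epoxy-1-hydroxy-4-[(2E)-4-hydroxy-4-methylpent-2-en-1-yl]-4,11-dimethylcycloundeca-2,6-diene-7-carbaldehyde
Conditions: Ti(OiPr)4 (0.3 equiv), D-(−)-diisopropyl tartrate (0.36 equiv), tBuOOH, 4 Å MS, CH2Cl2, −20 °C
Reagents that add atoms: tert-butyl hydroperoxide, CC(C)(C)OO
Why: Sharpless asymmetric epoxidation in the matched sense: with the (1R) carbinol the D-tartrate titanium complex delivers oxygen to the C10=C11 face that gives the erythro epoxy alcohol, which sets C10 and C11, while the C2=C3 alkene, the enal and the tertiary allylic alcohol react far more slowly and any (1S) epimer is left behind.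

Step 13
Reactants: 21 (1R,2E,4R,6E,10R,11R)-10,11-epoxy-1-hydroxy-4-[(2E)-4-hydroxy-4-methylpent-2-en-1-yl]-4,11-dimethylcycloundeca-2,6-diene-7-carbaldehyde; 22 3-methylbut-2-enoic acid
Product: 23 (1S,2E,4R,6E,10R,11S)-10,11-epoxy-7-formyl-4-[(2E)-4-hydroxy-4-methylpent-2-en-1-yl]-4,11-dimethylcycloundeca-2,6-dien-1-yl 3-methylbut-2-enoate
Conditions: PPh3, iPrO2CN=NCO2iPr, 22 (1.5 equiv), toluene, 0 °C → rt
Reagents that add atoms: none
Why: Mitsunobu esterification: SN2 attack of the carboxylate on the alkoxyphosphonium ion inverts C1 from R to S and gives the threo epoxy ester of the target, SN2′ attack is blocked because C3 is neopentylic, and the tertiary alcohol does not react.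

## Compound list

1 | 4-methylphenol (p-cresol) | Cc1ccc(O)cc1 | starting material
2 | allyltrimethylsilane | C=CC[Si](C)(C)C | starting material
3 | 4-allyl-4-methylcyclohexa-2,5-dien-1-one | C=CCC1(C)C=CC(=O)C=C1 | intermediate
4 | 2-methylbut-3-en-2-ol | C=CC(C)(C)O | starting material
5 | 4-[(2E)-4-hydroxy-4-methylpent-2-en-1-yl]-4-methylcyclohexa-2,5-dien-1-one | CC(C)(O)/C=C/CC1(C)C=CC(=O)C=C1 | intermediate
6 | (4R)-1-[diethoxy(methyl)silyloxy]-4-[(2E)-4-hydroxy-4-methylpent-2-en-1-yl]-4-methylcyclohexa-1,5-diene (silyl dienol ether, not isolated) | CCO[Si](C)(OCC)OC1=CC[C@@](C)(C/C=C/C(C)(C)O)C=C1 | intermediate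
7 | (4R)-6-hydroxy-4-[(2E)-4-hydroxy-4-methylpent-2-en-1-yl]-4-methylcyclohex-2-en-1-one (both C6 epimers) | O=C1C=C[C@](C)(C/C=C/C(C)(C)O)CC1O | intermediate
8 | (5R)-5-[(2E)-4-hydroxy-4-methylpent-2-en-1-yl]-5-methylcyclohex-3-ene-1,2-diol (diastereomers at C1 and C2) | OC1C=C[C@](C)(C/C=C/C(C)(C)O)CC1O | intermediate
9 | (2Z,4R)-4-[(2E)-4-hydroxy-4-methylpent-2-en-1-yl]-4-methylhex-2-enedial (not isolated) | O=C/C=C\[C@](C)(C/C=C/C(C)(C)O)CC=O | intermediate
10 | (2E,4R)-4-[(2E)-4-hydroxy-4-methylpent-2-en-1-yl]-4-methylhex-2-enedial | O=C/C=C/[C@](C)(C/C=C/C(C)(C)O)CC=O | intermediate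
11 | hex-4-yn-1-ol | CC#CCCCO | starting material
12 | chloridozirconocene (E)-alkenyl species of the zirconium alkoxide of 11, zirconium on the methyl-bearing carbon (not isolated) | C/[C-]=C\CCC[O-].[Zr+4].[Zr+4].[Cl-].[Cl-].c1cc[cH-]c1.c1cc[cH-]c1.c1cc[cH-]c1.c1cc[cH-]c1 | intermediate
13 | (4E)-5-iodohex-4-en-1-ol | C/C(I)=C\CCCO | intermediate
14 | (2E)-2,6-diiodohex-2-ene | C/C(I)=C\CCCI | intermediate
15 | [(4E)-5-iodohex-4-en-1-yl]triphenylphosphonium iodide | C/C(I)=C\CCC[P+](c1ccccc1)(c1ccccc1)c1ccccc1.[I-] | intermediate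
16 | ethyl formate | CCOC=O | starting material
17 | [(4E)-5-iodohex-4-en-1-ylidene]triphenyl-λ5-phosphane (not isolated) | C/C(I)=C\CCC=P(c1ccccc1)(c1ccccc1)c1ccccc1 | intermediate
18 | (5E)-6-iodo-2-(triphenyl-λ5-phosphanylidene)hept-5-enal | C/C(I)=C\CCC(C=O)=P(c1ccccc1)(c1ccccc1)c1ccccc1 | intermediate
19 | (2E,4R,6E)-4-[(2E)-4-hydroxy-4-methylpent-2-en-1-yl]-7-[(3E)-4-iodopent-3-en-1-yl]-4-methylocta-2,6-dienedial | O=C/C=C/[C@](C)(C/C=C/C(C)(C)O)C/C=C(/C=O)CC/C=C(\C)I | intermediate
20 | (1R,2E,4R,6E,10E)-1-hydroxy-4-[(2E)-4-hydroxy-4-methylpent-2-en-1-yl]-4,11-dimethylcycloundeca-2,6,10-triene-7-carbaldehyde | C/C1=C\CC/C(C=O)=C\C[C@@](C)(C/C=C/C(C)(C)O)/C=C/[C@H]1O | intermediate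
21 | (1R,2E,4R,6E,10R,11R)-10,11-epoxy-1-hydroxy-4-[(2E)-4-hydroxy-4-methylpent-2-en-1-yl]-4,11-dimethylcycloundeca-2,6-diene-7-carbaldehyde | O[C@@H]1/C=C/[C@](C)(C/C=C/C(C)(C)O)C/C=C(/C=O)CC[C@H]2O[C@]12C | intermediate
22 | 3-methylbut-2-enoic acid | CC(C)=CC(=O)O | starting material
23 | (1S,2E,4R,6E,10R,11S)-10,11-epoxy-7-formyl-4-[(2E)-4-hydroxy-4-methylpent-2-en-1-yl]-4,11-dimethylcycloundeca-2,6-dien-1-yl 3-methylbut-2-enoate | CC(C)=CC(=O)O[C@H]1/C=C/[C@](C)(C/C=C/C(C)(C)O)C/C=C(/C=O)CC[C@H]2O[C@]12C | target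

## Step count

Total: 13 steps. Longest linear sequence: 9 steps (steps 1–5 and 10–13, from p-cresol). The side branch to ylide 18 is 4 steps.

## Three steps most likely to fail

**Step 3 (the rhodium hydride may not tell CH3 from the CH2 chain, giving low ee at C4).** The fallback sets out from 5 and swaps the metal hydride for a biocatalytic ene reduction (old-yellow-enzyme-type ene-reductase, NADPH recycled with glucose and glucose dehydrogenase, pH 7 buffer, 30 °C). The enzyme tells the two enone arms apart by how the C4 substituents fit the active site. This gives (4S)-4-[(2E)-4-hydroxy-4-methylpent-2-en-1-yl]-4-methylcyclohex-2-en-1-one F1. Its kinetic potassium enolate (KN(SiMe3)2, 2.2 equiv, THF, −78 °C; only C6 carries acidic hydrogens) is then hydroxylated with 3-phenyl-2-(phenylsulfonyl)oxaziridine. The fallback comes back to the route at 7.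

**Step 11 (ring strain or oligomerisation in the Ni/Cr closure, or poor control of C1).** The fallback sets out from 10 and reverses the order of the two C–C bond formations, so that C1 is set intermolecularly and the ring is closed by the Wittig reaction.
- The saturated aldehyde of 10 is masked selectively (CeCl3·7H2O, HC(OMe)3, MeOH; the conjugated aldehyde does not acetalise) as (2E,4R)-4-[(2E)-4-hydroxy-4-methylpent-2-en-1-yl]-6,6-dimethoxy-4-methylhex-2-enal F2.
- Intermolecular Ni/Cr coupling of F2 with alkenyl iodide 18 (CrCl2, NiCl2, the same chiral sulfonamide ligand, Et3N, THF) gives (5E,7R,8E,10R)-7-hydroxy-10-[(2E)-4-hydroxy-4-methylpent-2-en-1-yl]-12,12-dimethoxy-6,10-dimethyl-2-(triphenyl-λ5-phosphanylidene)dodeca-5,8-dienal F3.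
- Acetal hydrolysis (pyridinium p-toluenesulfonate, acetone/water) and intramolecular Wittig reaction at high dilution (toluene, 90 °C) close the C6=C7 bond. The fallback comes back to the route at 20.

**Step 13 (the hindered Mitsunobu inversion next to the quaternary epoxide carbon may be slow or give elimination).** The fallback sets out from 19 and avoids any substitution at C1.
- The Ni/Cr closure is run with the antipodal ligand to give (1S,2E,4R,6E,10E)-1-hydroxy-4-[(2E)-4-hydroxy-4-methylpent-2-en-1-yl]-4,11-dimethylcycloundeca-2,6,10-triene-7-carbaldehyde F4.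
- F4 is esterified with retention with acid 22 (dicyclohexylcarbodiimide, 4-dimethylaminopyridine, CH2Cl2) to give (1S,2E,4R,6E,10E)-7-formyl-4-[(2E)-4-hydroxy-4-methylpent-2-en-1-yl]-4,11-dimethylcycloundeca-2,6,10-trien-1-yl 3-methylbut-2-enoate F5.
- The oxirane is installed last by reagent-controlled Shi epoxidation of the only trisubstituted electron-rich alkene. Conditions: fructose-derived ketone of the antipode that attacks the required face, KHSO5 (as 2KHSO5·KHSO4·K2SO4), K2CO3 buffer, MeCN/dimethoxymethane, 0 °C. The fallback comes back to the route at 23.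

## Further compounds

F1 | step 3 | (4S)-4-[(2E)-4-hydroxy-4-methylpent-2-en-1-yl]-4-methylcyclohex-2-en-1-one | O=C1C=C[C@](C)(C/C=C/C(C)(C)O)CC1
F2 | step 11 | (2E,4R)-4-[(2E)-4-hydroxy-4-methylpent-2-en-1-yl]-6,6-dimethoxy-4-methylhex-2-enal | O=C/C=C/[C@](C)(C/C=C/C(C)(C)O)CC(OC)OC
F3 | step 11 | (5E,7R,8E,10R)-7-hydroxy-10-[(2E)-4-hydroxy-4-methylpent-2-en-1-yl]-12,12-dimethoxy-6,10-dimethyl-2-(triphenyl-λ5-phosphanylidene)dodeca-5,8-dienal | COC(OC)C[C@@](C)(C/C=C/C(C)(C)O)/C=C/[C@@H](O)/C(C)=C/CCC(C=O)=P(c1ccccc1)(c1ccccc1)c1ccccc1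
F4 | step 13 | (1S,2E,4R,6E,10E)-1-hydroxy-4-[(2E)-4-hydroxy-4-methylpent-2-en-1-yl]-4,11-dimethylcycloundeca-2,6,10-triene-7-carbaldehyde | C/C1=C\CC/C(C=O)=C\C[C@@](C)(C/C=C/C(C)(C)O)/C=C/[C@@H]1O
F5 | step 13 | (1S,2E,4R,6E,10E)-7-formyl-4-[(2E)-4-hydroxy-4-methylpent-2-en-1-yl]-4,11-dimethylcycloundeca-2,6,10-trien-1-yl 3-methylbut-2-enoate | C/C1=C\CC/C(C=O)=C\C[C@@](C)(C/C=C/C(C)(C)O)/C=C/[C@@H]1OC(=O)C=C(C)C
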